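**Remarks on the chemistry (assumptions)**

- Isoflavone numbering is used for each half. Unit A is the 7-hydroxy half, whose ring B carries the ether oxygen at C3'. Unit B is the 8-chloro-5,7-dihydroxy half, and "ring A of unit B" is its chlorinated benzo ring.
- The target has no stereocentre and no stereogenic double bond. The racemic centres of 5, 11, 13 and 26 are transient.
- The atom mapping of the benzannulation was re-derived from 5 and 9 and agrees with 14 as drawn, so no structure needed correcting. The one constraint is that chlorine must sit on the sp3 carbon (C4) of the cyclobutenone. The isomer with chlorine on the vinylic carbon would put it at C6.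
- The precursor pair 5/9 is kept unchanged, because it already delivers the three ring oxygens differentiated (ethyl ether, silyl ether, free hydroxyl). The improvements are in how it is reached and used:
  - 9 is made in one step from a purchasable alkyne.
  - The benzylic silyl ether is oxidised directly to the aldehyde.
  - The benzylic zinc reagent is made from the chloride.
  - Acetal removal and pyranone closure are merged.
- 1 (hexane solution), 2, 6, 17, 18 and 21 are taken as purchasable.

## Structural features

Bisoflavolin L is a dimer of two isoflavones (3-arylchromen-4-ones) joined by one diaryl ether oxygen. In unit A (7-hydroxy) the pendant ring B carries a free hydroxyl at C4' and the ether oxygen at C3', and that oxygen is bonded to C4' of ring B of unit B, an 8-chloro-5,7-dihydroxyisoflavone. There is no stereocentre, so no relationship between neighbouring centres has to be built, and every problem is one of position. The fragile elements are the four phenols (the C5 hydroxyl of unit B is chelated to its C4 carbonyl), the two γ-pyranone rings, which hydroxide, amines and hard carbanions open at C2, and the aryl C–Cl bond, which rules out hydrogenolysis late in the route. The diaryl ether is unsymmetrical but unproblematic, because the ring on the unit B side is para-substituted by the carbon that becomes C3 of unit B and can carry an activating group for nucleophilic aromatic substitution. The real difficulty is ring A of unit B: a hexasubstituted benzene with oxygen on C5, C7 and C8a, chlorine on C8, hydrogen on C6 and the carbonyl carbon on C4a, in which the two ortho oxygens and the positions C6 and C8 are nearly equivalent, so that neither chlorination nor pyranone closure of a phloroglucinol-type ketone distinguishes them reliably. The key step exploits the fact that this ring divides into a four-carbon unit C8a–C8–C7–C6 (chlorine on C8, oxygen on C7) and a two-carbon unit C4a–C5 (side-chain carbon and oxygen), so that a cyclobutenone–alkyne benzannulation assembles it with chlorine locked next to the one hydroxyl that is released free.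

## Logic of the disconnections

**31 to 30.** The last bonds cut are four oxygen–protecting-group bonds: O–CH3 at C7 and C4' of unit A, O–C2H5 at C7 of unit B and O–Si at C5 of unit B. Cutting here keeps every earlier intermediate free of acidic phenols, which would quench the organometallic step and complicate the oxidations. The gain is a single final operation. The demand is one reagent that cleaves methyl, ethyl and silyl ethers while leaving the aryl chloride, the diaryl ether and both pyranones intact, which excludes hydrogenolysis.

**30 to 27.** The pyranone of unit B is opened at O1–C2 and C2–C3, which removes C2 as a one-carbon unit and leads through 29 and 28 back to 27. This is the standard deoxybenzoin logic and reduces unit B to a ketone whose ring A carries two ortho oxygens. The demand is strict: only the oxygen on C8a may be free when the ring closes, so in 27 that oxygen carries an acid-labile acetal and the C5 oxygen an acid-stable silyl group.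

**27 to 16 and 25.** After adjusting the oxidation level (27 back to 26), the C3–C4 bond of unit B is cut between the carbinol carbon and the benzylic carbon. This is the convergent cut: it separates the whole of unit A, with the diaryl ether attached, from ring A of unit B. The forward step needs a benzylic nucleophile mild enough to spare the pyranone of unit A, which is why 25 is an organozinc, made from 24.

**24 to 20 and 21.** Functional-group changes lead from 24 through 23 to 22, and 22 is cut at the aryl C–O bond on the unit B side of the diaryl ether. The para formyl group of 21 activates the fluorine-bearing carbon and afterwards becomes C3 of unit B, so no atom is wasted. The demand is a base and solvent that do not open the pyranone of 20.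

**20 to 17 and 18.** Unit A is cut at C4–C4a (aryl ketone bond) and at O1–C2 and C2–C3 (one-carbon unit), passing through 19. Both pieces are purchasable and carry the final oxygen pattern. The demand is acylation of 17 ortho to its hydroxyl, which the one-flask closure itself checks, since only that isomer can cyclise.

**16 to 14.** 16 is related to 15 by oxidation level at the benzylic carbon and 15 to 14 by the acetal on the C8a oxygen; no skeletal bond is cut. The gain is that 14 needs no further differentiation of its oxygens. The demand is an oxidation that converts the benzylic silyl ether without touching the aryl silyl ether.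

**14 to 5 and 9 (key).** Ring A is cut at C8a–C4a and C5–C6, and the C8a–C8 bond is traced back to the ring bond of 5 that opens and re-forms. This cut lets chlorine (on C8) and the free hydroxyl (on C8a) originate from neighbouring atoms of one small ring, while the C5 oxygen arrives already silylated from 9. A hexasubstituted benzene is thereby reduced to two fragments of four and three carbons. The demand is a single orientation of the ketene–alkyne cycloaddition within the cascade 10, 11, 12, 13.

**5 to 1 and 2.** 5 comes from 4 by removal of one chlorine, and 4 is cut at the two ring bonds C1–C2 and C3–C4 into 1 and the ketene 3, generated from 2. The forward step must stop the reduction at the monochloride.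

**9 to 6.** The C(sp)–O bond of 9 is cut, leading through 8 and 7 to 6. The forward step needs an electrophilic oxygen source for the acetylide and O-selective silylation of the ynolate.

## Other disconnections considered

**Alternative 1:** The cut runs through ring B of unit A at C1'–C6' and C2'–C3', so that the ether-bearing benzene ring is made from acyclic pieces. In the forward direction a secondary amine would convert aldehyde A2 into its enamine, which adds to enone A3 (Michael addition, C1'–C6'). The aryloxy-substituted α-carbon of the ketone then condenses with the aldehyde carbon (aldol condensation, C2'–C3') to give cyclohexenone A1, which would still have to be dehydrogenated to the aromatic ring.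
- In its favour: the ether oxygen enters by alkylating a phenoxide at an sp3 carbon, not by arylating an ortho-substituted phenol. The C4' oxygen arrives as a ketone and is thereby distinguished from the ether oxygen. The bromine of A1 is a handle for attaching unit B. Amine-catalysed Robinson annulations of aldehydes with vinyl ketones are well precedented.
- Against it here: the ring it builds is a plain 1,2,4-trisubstituted benzene that can be bought ready-made as 18. A3 is a polymerisation-prone vinyl ketone whose aldol step must enolise toward the oxygenated carbon. An extra aromatisation is needed, and the stereocentre of A1 is made only to be destroyed. The chlorine problem of unit B is left untouched.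
- Comparison: structurally both plans are de novo benzene syntheses, but the chosen one spends the ring construction where classical chemistry cannot discriminate positions, whereas this one spends it where a single substitution (step 8) suffices. Mechanistically the Robinson annulation is the better precedented key step, and on that point the alternative is the better. In step count it is the poorer, since annulation, aromatisation and a later union with unit B replace one step.

**Alternative 2:** The cut is the O1–C8a bond of unit B. In the forward direction K2CO3 would deprotonate hydroxymethylene ketone A5, and the enolate oxygen would displace the fluoride ortho to the ketone by addition–elimination, giving chromone A4.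
- In its favour: the chlorine position is again fixed by connectivity (fluorine and chlorine are neighbours in the arene), which is the equal of the chosen plan. There is only one leaving group, so no orthogonal protection of two ortho oxygens is needed, which is better than the chosen plan. Closure of ortho-fluoroaryl β-dicarbonyl enolates is established chemistry, again better than a benzannulation with an untried partner.
- Against it here: the regiochemical burden moves to arene A6, which must be obtained with fluorine and chlorine adjacent and then acylated at the position next to fluorine. The ring of A5 is deactivated toward nucleophilic substitution by two methoxy donors and relies on the ketone alone. The base-mediated formylation leading to A5 must spare the methyl arylacetate. Unit A would be built last on a large intermediate, which lengthens the linear sequence.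
- Comparison: on structure the two are equal in how they fix C8. On mechanism the alternative is the safer. On step economy the chosen plan makes ring A in one step from two short fragments and joins two finished halves, whereas this route pays for A6 and for a late construction of unit A. The totals should be similar, with the chosen route the more convergent.

**Alternative 3:** The cut is the C4–C4a bond of unit A. In the forward direction P2O5 in MeSO3H would activate the carboxylic acid of A8 to an acylium species that attacks the 3-methoxyphenoxy ring para to the methoxy group, closing the pyranone to give A7.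
- In its favour: the closure is guided by a para-directing methoxy group, and the Z acid is pre-organised. A7 carries bromine, so two complete chromones could be united by cross-coupling at a late stage; that would be shorter than the addition, oxidation and annulation of steps 11 to 13, and on that point the alternative is the better. Intramolecular Friedel–Crafts acylation is a secure reaction type.
- Against it here: it solves unit A, which the chosen plan obtains in one flask from 17 and 18 (step 7). A8 needs several steps and geometric control, since only the Z isomer can close. The strongly acidic medium may sulfonate the electron-rich diaryl ether or close ortho to the methoxy group. The chlorinated ring A still has to come from elsewhere.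
- Comparison: structurally it addresses a bond that poses no selectivity problem, while the chosen key step addresses the one that does. Mechanistically it is the better precedented. In steps it is longer for unit A but potentially shorter in the union. The two ideas are compatible, since ring A made by the chosen benzannulation could be elaborated into a coupling partner for A7.

Key step: step 4

## Route

Step 1
Reactants: 1 ethoxyacetylene; 2 trichloroacetyl chloride
Product: 4 4,4-dichloro-3-ethoxycyclobut-2-en-1-one, via dichloroketene 3 (not isolated)
Conditions: Zn(Cu), Et2O–DME, 0 °C → rt, slow addition of 2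
Reagents that add atoms: none
Why: Zinc reduces 2 to dichloroketene 3, which undergoes the ketene–alkyne (2+2) cycloaddition with the electron-rich alkyne 1; the nucleophilic terminal carbon of 1 bonds to the ketene carbonyl carbon, so the ethoxy group ends on C3 and the CCl2 carbon becomes C4. DME ties up the ZnCl2 formed and protects the acid-sensitive ynol ether.

Step 2
Reactants: 4 4,4-dichloro-3-ethoxycyclobut-2-en-1-one
Product: 5 racemic 4-chloro-3-ethoxycyclobut-2-en-1-one
Conditions: Zn dust (1.1 equiv), AcOH, TMEDA, EtOH, −10 → 0 °C
Reagents that add atoms: none
Why: Zinc reductive dehalogenation of an α-chloro ketone; the first C4–Cl bond of the gem-dichloride is cleaved faster than the remaining one, so near-stoichiometric zinc at low temperature should stop at the monochloride. The new C4 stereocentre is formed racemic by unselective protonation and is erased in step 4.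

Step 3
Reactants: 6 tert-butyldimethyl(prop-2-yn-1-yloxy)silane
Product: 9 3-(tert-butyldimethylsilyloxy)-1-(triisopropylsilyloxy)prop-1-yne, via lithium acetylide 7 (not isolated), via lithium ynolate 8 (not isolated)
Conditions: n-BuLi, THF, −78 °C; LiOOt-Bu (from t-BuOOH and LiN(SiMe3)2, THF, −78 °C), −78 → 0 °C; then i-Pr3SiOTf, −78 → 0 °C
Reagents that add atoms: tert-butyl hydroperoxide (as its lithium salt) CC(C)(C)OO; triisopropylsilyl trifluoromethanesulfonate CC(C)[Si](OS(=O)(=O)C(F)(F)F)(C(C)C)C(C)C
Why: Deprotonation gives acetylide 7, which is oxygenated by the electrophilic peroxide oxygen of LiOOt-Bu (acetylide-to-ynolate oxidation) to ynolate 8; the bulky silyl triflate then silylates 8 on oxygen, not on carbon. This is the standard one-flask entry to triisopropylsilyl ynol ethers from terminal alkynes.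

Step 4
Reactants: 5 racemic 4-chloro-3-ethoxycyclobut-2-en-1-one; 9 3-(tert-butyldimethylsilyloxy)-1-(triisopropylsilyloxy)prop-1-yne
Product: 14 6-({[tert-butyl(dimethyl)silyl]oxy}methyl)-2-chloro-3-ethoxy-5-[(triisopropylsilyl)oxy]phenol, via chlorovinylketene 10 (not isolated), via vinylcyclobutenone 11 (not isolated), via dienylketene 12 (not isolated), via cyclohexadienone 13 (not isolated)
Conditions: 9 (1.5 equiv), 2,6-di-tert-butyl-4-methylpyridine (0.1 equiv), toluene (0.1 M), 80 → 110 °C, sealed vessel
Reagents that add atoms: none
Why: Proposed new method: heating opens 5 by four-electron conrotatory electrocyclic cleavage of the C1–C4 bond, chlorine turning outward, to the chlorovinylketene 10; the electron-rich alkyne 9 then adds across the ketene C=C bond in a (2+2) cycloaddition in which its nucleophilic carbon (the one carrying CH2OTBS) bonds to the electrophilic ketene carbonyl carbon, giving 11 and forming C8a–C4a and C5–C6. A second four-electron opening of 11 gives dienylketene 12, whose (3E) isomer closes by thermal six-electron disrotatory electrocyclisation (ketene carbon to the chlorine-bearing terminus) to cyclohexadienone 13; this is the mode by which ring A, the only ring formed, is closed, and tautomerisation of 13 gives the aromatic phenol 14. The closest known reaction type is the Danheiser benzannulation of cyclobutenones with siloxyalkynes; what is new is a partner carrying both a 3-alkoxy group and a chlorine on the sp3 carbon. No stereocentre is created in 14, and the racemic centres of 5, 11 and 13 are all erased on aromatisation. The step needs one selectivity, the orientation of the ketene–alkyne cycloaddition, and this is secured by the polarisation of the siloxyalkyne, which places OTIPS meta and CH2OTBS ortho to the new hydroxyl. The chlorine position follows from connectivity alone, because chlorine stays on the carbon that ends up bonded to the ketene-derived C8a and can therefore only be C8. Excess 9, dilution and a hindered pyridine are meant to suppress ketene dimerisation, O-acylation of 14 by the ketene and acid-induced loss of the siloxyalkyne.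

Step 5
Reactants: 14 6-({[tert-butyl(dimethyl)silyl]oxy}methyl)-2-chloro-3-ethoxy-5-[(triisopropylsilyl)oxy]phenol
Product: 15 tert-butyl({3-chloro-4-ethoxy-2-(methoxymethoxy)-6-[(triisopropylsilyl)oxy]phenyl}methoxy)dimethylsilane
Conditions: MOMCl, i-Pr2NEt, CH2Cl2, 0 °C → rt
Reagents that add atoms: chloromethyl methyl ether COCCl
Why: O-Alkylation of the only free hydroxyl with an α-chloro ether under amine base; the ortho chlorine raises the acidity of this phenol and both silyl ethers are untouched. The acetal masks the C8a oxygen for the organometallic and oxidation steps and is orthogonal to the acid-stable aryl silyl ether.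

Step 6
Reactants: 15 tert-butyl({3-chloro-4-ethoxy-2-(methoxymethoxy)-6-[(triisopropylsilyl)oxy]phenyl}methoxy)dimethylsilane
Product: 16 3-chloro-4-ethoxy-2-(methoxymethoxy)-6-[(triisopropylsilyl)oxy]benzaldehyde
Conditions: DDQ (1.5 equiv), CH2Cl2–pH 7 phosphate buffer (10:1), 0 °C → rt
Reagents that add atoms: none
Why: Oxidative deprotection of an electron-rich benzylic silyl ether: DDQ abstracts hydride from the benzylic CH2, activated by two ortho and one para oxygen substituents, and water removes the silyl group from the resulting silyloxocarbenium ion to give the aldehyde directly. This avoids acid desilylation to a benzylic alcohol that ionises easily, and avoids fluoride, which would strip the aryl silyl ether first.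

Step 7
Reactants: 17 3-methoxyphenol; 18 3-hydroxy-4-methoxyphenylacetic acid
Product: 20 3-(3-hydroxy-4-methoxyphenyl)-7-methoxy-4H-chromen-4-one, via deoxybenzoin 19 (not isolated)
Conditions: BF3·OEt2 (solvent), 85 °C; then DMF, MeSO2Cl, 70 °C; aq. NaOAc work-up
Reagents that add atoms: N,N-dimethylformamide CN(C)C=O
Why: Friedel–Crafts acylation of 17 by 18 in BF3·OEt2 goes ortho to the hydroxyl and para to the methoxy group to give the chelated deoxybenzoin 19; the Vilsmeier-type reagent from DMF and MeSO2Cl then formylates the activated CH2 and the ortho oxygen closes the pyranone (one-carbon annulation). A ketone acylated para to the hydroxyl cannot cyclise and is removed at this stage.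

Step 8
Reactants: 20 3-(3-hydroxy-4-methoxyphenyl)-7-methoxy-4H-chromen-4-one; 21 4-fluorobenzaldehyde
Product: 22 4-[2-methoxy-5-(7-methoxy-4-oxo-4H-chromen-3-yl)phenoxy]benzaldehyde
Conditions: Cs2CO3, DMSO, 90 °C
Reagents that add atoms: none
Why: Nucleophilic aromatic substitution by addition–elimination: the caesium phenoxide of 20 attacks the fluorine-bearing carbon of 21, activated by the para formyl group. Anhydrous carbonate in DMSO at moderate temperature spares the pyranone, which is opened only by hydroxide or amines.

Step 9
Reactants: 22 4-[2-methoxy-5-(7-methoxy-4-oxo-4H-chromen-3-yl)phenoxy]benzaldehyde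
Product: 23 3-{3-[4-(hydroxymethyl)phenoxy]-4-methoxyphenyl}-7-methoxy-4H-chromen-4-one
Conditions: NaBH4 (0.5 equiv), THF–MeOH, 0 °C
Reagents that add atoms: none
Why: Hydride reduction of the aldehyde; at 0 °C with little excess NaBH4 the aryl aldehyde should be reduced far faster than the vinylogous-ester carbonyl of the chromone.

Step 10
Reactants: 23 3-{3-[4-(hydroxymethyl)phenoxy]-4-methoxyphenyl}-7-methoxy-4H-chromen-4-one
Product: 24 3-{3-[4-(chloromethyl)phenoxy]-4-methoxyphenyl}-7-methoxy-4H-chromen-4-one
Conditions: SOCl2, cat. DMF, CH2Cl2, 0 °C → rt
Reagents that add atoms: thionyl chloride O=S(Cl)Cl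
Why: Conversion of the benzylic alcohol to the chloride through its chlorosulfite, assisted by the para aryloxy group. The chloride is preferred to the bromide because it inserts zinc with less Wurtz-type homocoupling.

Step 11
Reactants: 24 3-{3-[4-(chloromethyl)phenoxy]-4-methoxyphenyl}-7-methoxy-4H-chromen-4-one; 16 3-chloro-4-ethoxy-2-(methoxymethoxy)-6-[(triisopropylsilyl)oxy]benzaldehyde
Product: 26 racemic 1-{3-chloro-4-ethoxy-2-(methoxymethoxy)-6-[(triisopropylsilyl)oxy]phenyl}-2-{4-[2-methoxy-5-(7-methoxy-4-oxo-4H-chromen-3-yl)phenoxy]phenyl}ethan-1-ol, via benzylzinc chloride 25 (not isolated)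
Conditions: Zn dust, LiCl, THF, 25 °C; then 16, MgCl2, THF, 0 → 25 °C; aq. NH4Cl
Reagents that add atoms: none
Why: LiCl-assisted direct insertion of zinc into the benzylic C–Cl bond gives 25, a nucleophile mild enough to leave the chromone of unit A untouched; with MgCl2 as Lewis acid it adds 1,2 to aldehyde 16 and forms the C3–C4 bond of unit B. The carbinol stereocentre is formed racemic, needs no control and is removed in step 12.

Step 12
Reactants: 26 racemic 1-{3-chloro-4-ethoxy-2-(methoxymethoxy)-6-[(triisopropylsilyl)oxy]phenyl}-2-{4-[2-methoxy-5-(7-methoxy-4-oxo-4H-chromen-3-yl)phenoxy]phenyl}ethan-1-ol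
Product: 27 1-{3-chloro-4-ethoxy-2-(methoxymethoxy)-6-[(triisopropylsilyl)oxy]phenyl}-2-{4-[2-methoxy-5-(7-methoxy-4-oxo-4H-chromen-3-yl)phenoxy]phenyl}ethan-1-one
Conditions: Dess–Martin periodinane, CH2Cl2, 0 °C → rt
Reagents that add atoms: none
Why: Dess–Martin oxidation of a secondary benzylic alcohol to the ketone under near-neutral conditions that leave the acetal, the silyl ether and both electron-rich rings alone; it removes the only stereocentre of the intermediate.

Step 13
Reactants: 27 1-{3-chloro-4-ethoxy-2-(methoxymethoxy)-6-[(triisopropylsilyl)oxy]phenyl}-2-{4-[2-methoxy-5-(7-methoxy-4-oxo-4H-chromen-3-yl)phenoxy]phenyl}ethan-1-one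
Product: 30 8-chloro-7-ethoxy-3-{4-[2-methoxy-5-(7-methoxy-4-oxo-4H-chromen-3-yl)phenoxy]phenyl}-5-[(triisopropylsilyl)oxy]-4H-chromen-4-one, via enaminone 28 (not isolated), via hydroxy enaminone 29 (not isolated)
Conditions: Me2NCH(OMe)2, toluene, 90 °C; evaporate; then 3 M aq. HCl, THF, 50 °C
Reagents that add atoms: N,N-dimethylformamide dimethyl acetal COC(OC)N(C)C
Why: Condensation of the doubly activated CH2 of 27 with the amide acetal gives enaminone 28 and supplies C2; aqueous HCl then cleaves the methoxymethyl acetal, and the liberated C8a hydroxyl of 29 adds to the β-carbon and expels dimethylamine (addition–elimination, 6-endo closure) to give the pyranone. Because the C5 oxygen still carries its acid-stable silyl group, only the oxygen next to the chlorinated carbon can close, which fixes chlorine at C8.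

Step 14
Reactants: 30 8-chloro-7-ethoxy-3-{4-[2-methoxy-5-(7-methoxy-4-oxo-4H-chromen-3-yl)phenoxy]phenyl}-5-[(triisopropylsilyl)oxy]-4H-chromen-4-one
Product: 31 bisoflavolin L, 8-chloro-5,7-dihydroxy-3-{4-[2-hydroxy-5-(7-hydroxy-4-oxo-4H-chromen-3-yl)phenoxy]phenyl}-4H-chromen-4-one
Conditions: BBr3 (12 equiv), CH2Cl2, −78 °C → rt; then H2O
Reagents that add atoms: none
Why: Lewis-acid ether cleavage: BBr3 coordinates each ether oxygen and bromide attacks the methyl and ethyl carbons by SN2, while the peri silyl ether at C5 is cleaved through chelation to the C4 carbonyl; hydrolysis of the aryl borates on work-up frees the four phenols. The diaryl ether, the aryl chloride and both pyranones are inert to these conditions, and no stereocentre is involved.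

## Compound list

1 | ethoxyacetylene | CCOC#C | starting material
2 | trichloroacetyl chloride | O=C(Cl)C(Cl)(Cl)Cl | starting material
3 | dichloroketene (formed in the flask, not isolated) | O=C=C(Cl)Cl | intermediate
4 | 4,4-dichloro-3-ethoxycyclobut-2-en-1-one | CCOC1=CC(=O)C1(Cl)Cl | intermediate
5 | racemic 4-chloro-3-ethoxycyclobut-2-en-1-one | CCOC1=CC(=O)C1Cl | intermediate
6 | tert-butyldimethyl(prop-2-yn-1-yloxy)silane | C#CCO[Si](C)(C)C(C)(C)C | starting material
7 | lithium acetylide of 6 (not isolated) | [Li]C#CCO[Si](C)(C)C(C)(C)C | intermediate
8 | lithium 3-(tert-butyldimethylsilyloxy)prop-1-yn-1-olate (not isolated) | [Li]OC#CCO[Si](C)(C)C(C)(C)C | intermediate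
9 | 3-(tert-butyldimethylsilyloxy)-1-(triisopropylsilyloxy)prop-1-yne | CC(C)[Si](OC#CCO[Si](C)(C)C(C)(C)C)(C(C)C)C(C)C | intermediate
10 | (3Z)-4-chloro-3-ethoxybuta-1,3-dien-1-one (not isolated) | O=C=C/C(OCC)=C/Cl | intermediate
11 | racemic 2-({[tert-butyl(dimethyl)silyl]oxy}methyl)-4-[(Z)-2-chloro-1-ethoxyethenyl]-3-[(triisopropylsilyl)oxy]cyclobut-2-en-1-one (not isolated) | O=C1C(CO[Si](C)(C)C(C)(C)C)=C(O[Si](C(C)C)(C(C)C)C(C)C)C1/C(OCC)=C/Cl | intermediate
12 | (3E,5Z)-2-({[tert-butyl(dimethyl)silyl]oxy}methyl)-6-chloro-5-ethoxy-3-[(triisopropylsilyl)oxy]hexa-1,3,5-trien-1-one (not isolated) | O=C=C(CO[Si](C)(C)C(C)(C)C)/C(O[Si](C(C)C)(C(C)C)C(C)C)=C\C(OCC)=C\Cl | intermediate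
13 | racemic 2-({[tert-butyl(dimethyl)silyl]oxy}methyl)-6-chloro-5-ethoxy-3-[(triisopropylsilyl)oxy]cyclohexa-2,4-dien-1-one (not isolated) | O=C1C(CO[Si](C)(C)C(C)(C)C)=C(O[Si](C(C)C)(C(C)C)C(C)C)C=C(OCC)C1Cl | intermediate
14 | 6-({[tert-butyl(dimethyl)silyl]oxy}methyl)-2-chloro-3-ethoxy-5-[(triisopropylsilyl)oxy]phenol | Oc1c(CO[Si](C)(C)C(C)(C)C)c(O[Si](C(C)C)(C(C)C)C(C)C)cc(OCC)c1Cl | intermediate
15 | tert-butyl({3-chloro-4-ethoxy-2-(methoxymethoxy)-6-[(triisopropylsilyl)oxy]phenyl}methoxy)dimethylsilane | COCOc1c(CO[Si](C)(C)C(C)(C)C)c(O[Si](C(C)C)(C(C)C)C(C)C)cc(OCC)c1Cl | intermediate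
16 | 3-chloro-4-ethoxy-2-(methoxymethoxy)-6-[(triisopropylsilyl)oxy]benzaldehyde | COCOc1c(C=O)c(O[Si](C(C)C)(C(C)C)C(C)C)cc(OCC)c1Cl | intermediate
17 | 3-methoxyphenol | COc1cccc(O)c1 | starting material
18 | 3-hydroxy-4-methoxyphenylacetic acid | COc1ccc(CC(=O)O)cc1O | starting material
19 | 1-(2-hydroxy-4-methoxyphenyl)-2-(3-hydroxy-4-methoxyphenyl)ethan-1-one (not isolated) | COc1ccc(C(=O)Cc2ccc(OC)c(O)c2)c(O)c1 | intermediate
20 | 3-(3-hydroxy-4-methoxyphenyl)-7-methoxy-4H-chromen-4-one | COc1ccc2c(c1)occ(-c1ccc(OC)c(O)c1)c2=O | intermediate
21 | 4-fluorobenzaldehyde | O=Cc1ccc(F)cc1 | starting material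
22 | 4-[2-methoxy-5-(7-methoxy-4-oxo-4H-chromen-3-yl)phenoxy]benzaldehyde | COc1ccc2c(c1)occ(-c1ccc(OC)c(Oc3ccc(C=O)cc3)c1)c2=O | intermediate
23 | 3-{3-[4-(hydroxymethyl)phenoxy]-4-methoxyphenyl}-7-methoxy-4H-chromen-4-one | COc1ccc2c(c1)occ(-c1ccc(OC)c(Oc3ccc(CO)cc3)c1)c2=O | intermediate
24 | 3-{3-[4-(chloromethyl)phenoxy]-4-methoxyphenyl}-7-methoxy-4H-chromen-4-one | COc1ccc2c(c1)occ(-c1ccc(OC)c(Oc3ccc(CCl)cc3)c1)c2=O | intermediate
25 | {4-[2-methoxy-5-(7-methoxy-4-oxo-4H-chromen-3-yl)phenoxy]benzyl}zinc chloride (not isolated) | COc1ccc2c(c1)occ(-c1ccc(OC)c(Oc3ccc(C[Zn]Cl)cc3)c1)c2=O | intermediate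
26 | racemic 1-{3-chloro-4-ethoxy-2-(methoxymethoxy)-6-[(triisopropylsilyl)oxy]phenyl}-2-{4-[2-methoxy-5-(7-methoxy-4-oxo-4H-chromen-3-yl)phenoxy]phenyl}ethan-1-ol | COCOc1c(C(O)Cc2ccc(Oc3cc(-c4coc5cc(OC)ccc5c4=O)ccc3OC)cc2)c(O[Si](C(C)C)(C(C)C)C(C)C)cc(OCC)c1Cl | intermediate
27 | 1-{3-chloro-4-ethoxy-2-(methoxymethoxy)-6-[(triisopropylsilyl)oxy]phenyl}-2-{4-[2-methoxy-5-(7-methoxy-4-oxo-4H-chromen-3-yl)phenoxy]phenyl}ethan-1-one | COCOc1c(C(=O)Cc2ccc(Oc3cc(-c4coc5cc(OC)ccc5c4=O)ccc3OC)cc2)c(O[Si](C(C)C)(C(C)C)C(C)C)cc(OCC)c1Cl | intermediate
28 | (2E)-1-{3-chloro-4-ethoxy-2-(methoxymethoxy)-6-[(triisopropylsilyl)oxy]phenyl}-3-(dimethylamino)-2-{4-[2-methoxy-5-(7-methoxy-4-oxo-4H-chromen-3-yl)phenoxy]phenyl}prop-2-en-1-one (not isolated) | COCOc1c(C(=O)/C(=C/N(C)C)c2ccc(Oc3cc(-c4coc5cc(OC)ccc5c4=O)ccc3OC)cc2)c(O[Si](C(C)C)(C(C)C)C(C)C)cc(OCC)c1Cl | intermediate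
29 | (2E)-1-{3-chloro-4-ethoxy-2-hydroxy-6-[(triisopropylsilyl)oxy]phenyl}-3-(dimethylamino)-2-{4-[2-methoxy-5-(7-methoxy-4-oxo-4H-chromen-3-yl)phenoxy]phenyl}prop-2-en-1-one (not isolated) | Oc1c(C(=O)/C(=C/N(C)C)c2ccc(Oc3cc(-c4coc5cc(OC)ccc5c4=O)ccc3OC)cc2)c(O[Si](C(C)C)(C(C)C)C(C)C)cc(OCC)c1Cl | intermediate
30 | 8-chloro-7-ethoxy-3-{4-[2-methoxy-5-(7-methoxy-4-oxo-4H-chromen-3-yl)phenoxy]phenyl}-5-[(triisopropylsilyl)oxy]-4H-chromen-4-one | CCOc1cc(O[Si](C(C)C)(C(C)C)C(C)C)c2c(c1Cl)occ(-c1ccc(Oc3cc(-c4coc5cc(OC)ccc5c4=O)ccc3OC)cc1)c2=O | intermediate
31 | bisoflavolin L, 8-chloro-5,7-dihydroxy-3-{4-[2-hydroxy-5-(7-hydroxy-4-oxo-4H-chromen-3-yl)phenoxy]phenyl}-4H-chromen-4-one | O=c1c(-c2ccc(O)c(Oc3ccc(-c4coc5c(Cl)c(O)cc(O)c5c4=O)cc3)c2)coc2cc(O)ccc12 | target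

## Step count and least certain steps

Total: 14 steps. Longest linear sequence: 9 steps (1, 2, 4, 5, 6, 11, 12, 13, 14). The unit A branch (7, 8, 9, 10, then 11 to 14) is 8 steps.

**Step 4 (key step, proposed new method).** The most likely failure is that the partners are consumed before they meet. The 3-alkoxy group stabilises 5 against ring opening, so the temperature required may be one at which 9 rearranges to a silylketene or is destroyed by traces of HCl lost from 5. The chlorovinylketene 10 may also dimerise or acylate the phenol as it forms.
Fallback (known chemistry), setting out from 4 and using 9, returning at 14: exhaustive dechlorination of 4 with excess Zn dust, AcOH and TMEDA would give 3-ethoxycyclobut-2-en-1-one F1. Thermal benzannulation of F1 with 9 in toluene, the established cyclobutenone–siloxyalkyne reaction with no halogen on the four-membered ring, would give 2-({[tert-butyl(dimethyl)silyl]oxy}methyl)-5-ethoxy-3-[(triisopropylsilyl)oxy]phenol F2. Amine-catalysed ortho-chlorination of the free phenol (N-chlorosuccinimide, cat. i-Pr2NH, CH2Cl2) would then place chlorine between the hydroxyl and the ethoxy group, which is 14. The price is that the chlorine position is then set by reagent control (ortho against para to the free hydroxyl), not by connectivity.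

**Step 2.** The likely failure is over-reduction to the chlorine-free cyclobutenone or incomplete conversion, because the two C–Cl bonds differ only moderately in rate of reduction. Allylic migration of chlorine in 4 before reduction is a further risk.
Fallback, setting out from 1 and returning at 5: slow addition of chloroacetyl chloride to Et3N and 1 in Et2O would generate chloroketene F3 in the presence of the ynol ether and give 5 directly by (2+2) cycloaddition, so that 4 and the partial reduction are bypassed.

**Step 6.** The likely failure is incomplete hydride abstraction, or oxidative degradation of the very electron-rich ring through its radical cation. Loss of the acetal through acid released from the reduced quinone is also possible.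
Fallback, setting out from 15 and returning at 16: buffered HF·pyridine in THF–pyridine at 0 °C would remove the primary alkyl silyl group in preference to the hindered aryl silyl ether and give {3-chloro-4-ethoxy-2-(methoxymethoxy)-6-[(triisopropylsilyl)oxy]phenyl}methanol F4, which would be oxidised with MnO2 in CH2Cl2 to 16. This is a two-step deprotection and oxidation in place of the one-step hydride abstraction.

**Step 11.** The likely failure is slow addition to the di-ortho-substituted, electron-rich aldehyde, so that the organozinc is lost by protonation or homocoupling. Wurtz-type coupling during zinc insertion is the second risk.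
Fallback, setting out from 16 and 25, returning at 27 and making step 12 unnecessary: chlorite oxidation of 16 (NaClO2, NaH2PO4, 2-methylbut-2-ene, t-BuOH–H2O) would give 3-chloro-4-ethoxy-2-(methoxymethoxy)-6-[(triisopropylsilyl)oxy]benzoic acid F5. Carbodiimide coupling with ethanethiol would give S-ethyl 3-chloro-4-ethoxy-2-(methoxymethoxy)-6-[(triisopropylsilyl)oxy]benzenecarbothioate F6. Palladium-catalysed acylation of 25 by F6 (PdCl2(PPh3)2, THF–toluene; Fukuyama coupling) would give the ketone 27 directly. The C–C bond is then made by cross-coupling at an acyl carbon, not by carbonyl addition.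

**Step 13.** The likely failure is loss of the C5 silyl group under the hot amide-acetal conditions, which release methoxide; the other ortho oxygen could then close the ring and chlorine would end at C6. Sluggish condensation at the twisted, hindered ketone is the second risk.
Fallback, setting out from 27 and returning at 30: the acetal would be cleaved first (3 M aq. HCl, THF) to give 1-{3-chloro-4-ethoxy-2-hydroxy-6-[(triisopropylsilyl)oxy]phenyl}-2-{4-[2-methoxy-5-(7-methoxy-4-oxo-4H-chromen-3-yl)phenoxy]phenyl}ethan-1-one F7. The pyranone would then be closed under purely acidic Vilsmeier-type conditions (BF3·OEt2, DMF, MeSO2Cl, rt → 50 °C), in which no alkoxide or amine base is present to attack silicon.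

## Further compounds

F1 | step 4 | 3-ethoxycyclobut-2-en-1-one | CCOC1=CC(=O)C1
F2 | step 4 | 2-({[tert-butyl(dimethyl)silyl]oxy}methyl)-5-ethoxy-3-[(triisopropylsilyl)oxy]phenol | Oc1cc(OCC)cc(O[Si](C(C)C)(C(C)C)C(C)C)c1CO[Si](C)(C)C(C)(C)C
F3 | step 2 | chloroketene | O=C=CCl
F4 | step 6 | {3-chloro-4-ethoxy-2-(methoxymethoxy)-6-[(triisopropylsilyl)oxy]phenyl}methanol | COCOc1c(CO)c(O[Si](C(C)C)(C(C)C)C(C)C)cc(OCC)c1Cl
F5 | step 11 | 3-chloro-4-ethoxy-2-(methoxymethoxy)-6-[(triisopropylsilyl)oxy]benzoic acid | COCOc1c(C(=O)O)c(O[Si](C(C)C)(C(C)C)C(C)C)cc(OCC)c1Cl
F6 | step 11 | S-ethyl 3-chloro-4-ethoxy-2-(methoxymethoxy)-6-[(triisopropylsilyl)oxy]benzenecarbothioate | CCSC(=O)c1c(OCOC)c(Cl)c(OCC)cc1O[Si](C(C)C)(C(C)C)C(C)C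
F7 | step 13 | 1-{3-chloro-4-ethoxy-2-hydroxy-6-[(triisopropylsilyl)oxy]phenyl}-2-{4-[2-methoxy-5-(7-methoxy-4-oxo-4H-chromen-3-yl)phenoxy]phenyl}ethan-1-one | Oc1c(C(=O)Cc2ccc(Oc3cc(-c4coc5cc(OC)ccc5c4=O)ccc3OC)cc2)c(O[Si](C(C)C)(C(C)C)C(C)C)cc(OCC)c1Cl
A1 | alternative 1 | racemic methyl 2-[3-(4-bromophenoxy)-4-oxocyclohex-2-en-1-yl]acetate | COC(=O)CC1CCC(=O)C(Oc2ccc(Br)cc2)=C1
A2 | alternative 1 | methyl 4-oxobutanoate | COC(=O)CCC=O
A3 | alternative 1 | 1-(4-bromophenoxy)but-3-en-2-one | C=CC(=O)COc1ccc(Br)cc1
A4 | alternative 2 | methyl 2-{3-[4-(8-chloro-5,7-dimethoxy-4-oxo-4H-chromen-3-yl)phenoxy]-4-methoxyphenyl}acetate | COC(=O)Cc1ccc(OC)c(Oc2ccc(-c3coc4c(Cl)c(OC)cc(OC)c4c3=O)cc2)c1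
A5 | alternative 2 | methyl 2-(3-{4-[(Z)-1-(3-chloro-2-fluoro-4,6-dimethoxyphenyl)-3-hydroxy-1-oxoprop-2-en-2-yl]phenoxy}-4-methoxyphenyl)acetate | COC(=O)Cc1ccc(OC)c(Oc2ccc(/C(=C/O)C(=O)c3c(F)c(Cl)c(OC)cc3OC)cc2)c1
A6 | alternative 2 | 2-chloro-1-fluoro-3,5-dimethoxybenzene | Fc1c(Cl)c(OC)cc(OC)c1
A7 | alternative 3 | 3-[3-(4-bromophenoxy)-4-methoxyphenyl]-7-methoxy-4H-chromen-4-one | COc1ccc2c(c1)occ(-c1ccc(OC)c(Oc3ccc(Br)cc3)c1)c2=O
A8 | alternative 3 | (Z)-2-[3-(4-bromophenoxy)-4-methoxyphenyl]-3-(3-methoxyphenoxy)prop-2-enoic acid | OC(=O)/C(=C\Oc1cccc(OC)c1)c1ccc(OC)c(Oc2ccc(Br)cc2)c1
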